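The 14-membered carbocycle is opened at C6–C7 (numbering: C1 carries the isopropenyl group, C4 the ester, C6, C10 and C13 are the ketone carbons, C8 and C11 the ether-bridged ring carbons). Both atoms are electrophiles in the precursor: C7 is a neopentyl iodide on the quaternary oxolanone carbon C8 and C6 a 2-pyridyl thioester. A nickel-catalysed reductive cross-electrophile coupling unites them through a C7 radical, which neither SN2 chemistry nor a β-alkoxy organometallic could do, and forms the β-alkoxy ketone and the macrocycle in the last step under neutral conditions. The precursor is a linear iodo thioester built on a stereodefined trans-2,5-disubstituted oxolan-3-one, itself joined to a carvone-derived chain by the same reaction.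

Key step: step 17

Locants used below: C1 (CH, isopropenyl), C2, C3=C4 (C4 bears CO2Me), C5, C6 (C=O), C7, C8 (quaternary, CH3, O), C9, C10 (C=O), C11 (CH–O), C12, C13 (C=O), C14; the ether oxygen links C8 and C11.

Remark: (R)-2-methylglycidol (1) and (4-methoxyphenyl)methyl bromoacetate (13) are taken as purchasable; phosphonate 14 is used as the racemate because its stereocentre is lost in step 9.

Abbreviations: TBS = tert-butyldimethylsilyl; PMB = 4-methoxybenzyl; dtbbpy = 4,4'-di-tert-butyl-2,2'-bipyridine; DMA = N,N-dimethylacetamide; CSA = camphorsulfonic acid.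

**Oxolane core (C7–C12)**

Step 1
Reactants: 1 (R)-(2-methyloxiran-2-yl)methanol
Product: 2 (S)-tert-butyldimethyl[(2-methyloxiran-2-yl)methoxy]silane
Conditions: TBSCl, imidazole, CH2Cl2, 0 °C to rt
Reagents that add atoms: tert-butyldimethylsilyl chloride, CC(C)(C)[Si](C)(C)Cl
Why: Imidazole-promoted silylation of the primary alcohol leaves the epoxide and the quaternary centre (future C8) untouched and blocks this oxygen from competing in the later epoxide-opening cyclisation.

Step 2
Reactants: 2 (S)-tert-butyldimethyl[(2-methyloxiran-2-yl)methoxy]silane; 3 prop-2-yn-1-ol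
Product: 4 (5S)-6-[(tert-butyldimethylsilyl)oxy]-5-methylhex-2-yne-1,5-diol
Conditions: LiNH2 (2 equiv per 3), NH3(l)/THF, −33 °C to rt; aq. NH4Cl
Reagents that add atoms: none
Why: Acetylide alkylation, in which the dilithio derivative of 3 opens the 2,2-disubstituted epoxide by SN2 at its CH2 terminus, forms C9–C10 and leaves the C8–O bond and hence the C8 configuration intact.

Step 3
Reactants: 4 (5S)-6-[(tert-butyldimethylsilyl)oxy]-5-methylhex-2-yne-1,5-diol
Product: 5 (2E,5S)-6-[(tert-butyldimethylsilyl)oxy]-5-methylhex-2-ene-1,5-diol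
Conditions: NaAlH2(OCH2CH2OMe)2 (Red-Al), THF, 0 °C to rt
Reagents that add atoms: none
Why: Hydroxyl-directed trans-hydroalumination of the propargylic alcohol followed by protonolysis should give the E-allylic alcohol needed for a trans-epoxide.

Step 4
Reactants: 5 (2E,5S)-6-[(tert-butyldimethylsilyl)oxy]-5-methylhex-2-ene-1,5-diol
Product: 7 (2R,3S,5S)-5-{[(tert-butyldimethylsilyl)oxy]methyl}-2-(hydroxymethyl)-5-methyloxolan-3-ol, via epoxy alcohol 6 (not isolated)
Conditions: Ti(OiPr)4 (10 mol %), L-(+)-diethyl tartrate (12 mol %), t-BuOOH, 4 Å MS, CH2Cl2, −20 °C; then CSA (30 mol %), 0 °C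
Reagents that add atoms: tert-butyl hydroperoxide, CC(C)(C)OO
Why: Sharpless asymmetric epoxidation with L-(+)-tartrate sets the (2S,3S)-epoxide under reagent control, and acid-catalysed 5-endo epoxide opening by the tertiary C8 hydroxyl at C11 with inversion (the 4-exo alternative being strained) fixes C11 relative to the pool-derived C8, while the C10 carbinol centre is removed later by oxidation.

Step 5
Reactants: 7 (2R,3S,5S)-5-{[(tert-butyldimethylsilyl)oxy]methyl}-2-(hydroxymethyl)-5-methyloxolan-3-ol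
Product: 8 (2S,3S,5S)-5-{[(tert-butyldimethylsilyl)oxy]methyl}-2-(iodomethyl)-5-methyloxolan-3-ol
Conditions: PPh3, I2, imidazole, THF, 0 °C
Reagents that add atoms: iodine, II
Why: Appel-type iodination is selective for the primary over the secondary hydroxyl at low temperature and proceeds by SN2 at C12 without touching a stereocentre.

**Chain (C13–C6)**

Step 6
Reactants: 9 (S)-(+)-carvone
Product: 10 (1S,4S,6S)-1-methyl-4-(prop-1-en-2-yl)-7-oxabicyclo[4.1.0]heptan-2-one
Conditions: H2O2 (30% aq), NaOH (cat.), MeOH, 0 °C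
Reagents that add atoms: hydrogen peroxide, OO
Why: Weitz–Scheffer nucleophilic epoxidation attacks only the electron-poor enone double bond, anti to the isopropenyl group, and leaves the isopropenyl alkene intact (the two new centres are destroyed in step 7).

Step 7
Reactants: 10 (1S,4S,6S)-1-methyl-4-(prop-1-en-2-yl)-7-oxabicyclo[4.1.0]heptan-2-one
Product: 11 (3S)-5-oxo-3-(prop-1-en-2-yl)pentanoic acid
Conditions: H5IO6 (2.2 equiv), THF/H2O, 0 °C to rt
Reagents that add atoms: periodic acid, OI(=O)(O)(O)(O)O; water, O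
Why: Periodic acid hydrates the epoxide and then cleaves both the glycol and the α-ketol (Malaprade-type cleavages), excising the methyl-bearing ring carbon as acetic acid and leaving the C13 acid and the C3 aldehyde on either side of the untouched C1 stereocentre.

Step 8
Reactants: 12 methyl 2-[bis(2,2,2-trifluoroethoxy)phosphoryl]acetate; 13 (4-methoxyphenyl)methyl 2-bromoacetate
Product: 14 4-[(4-methoxyphenyl)methyl] 1-methyl 2-[bis(2,2,2-trifluoroethoxy)phosphoryl]butanedioate (racemic)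
Conditions: NaH, THF, 0 °C to rt
Reagents that add atoms: none
Why: SN2 C-alkylation of the sodium phosphonoacetate enolate by the α-bromo ester gives the phosphonosuccinate that carries C4, C5 and C6.

Step 9
Reactants: 11 (3S)-5-oxo-3-(prop-1-en-2-yl)pentanoic acid; 14 4-[(4-methoxyphenyl)methyl] 1-methyl 2-[bis(2,2,2-trifluoroethoxy)phosphoryl]butanedioate
Product: 15 (3S,5Z)-6-(methoxycarbonyl)-8-[(4-methoxyphenyl)methoxy]-8-oxo-3-(prop-1-en-2-yl)oct-5-enoic acid
Conditions: KN(SiMe3)2 (2 equiv), 18-crown-6, THF, −78 °C; aq. NaH2PO4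
Reagents that add atoms: none
Why: Still–Gennari variant of the Horner–Wadsworth–Emmons olefination, in which fast irreversible elimination from the kinetic adduct of the bis(trifluoroethyl)phosphonate places the aldehyde-derived chain cis to the methyl ester (Z), the carboxylic acid being carried as its potassium salt.

Step 10
Reactants: 15 (3S,5Z)-6-(methoxycarbonyl)-8-[(4-methoxyphenyl)methoxy]-8-oxo-3-(prop-1-en-2-yl)oct-5-enoic acid
Product: 16 4-[(4-methoxyphenyl)methyl] 1-methyl (2Z)-2-[(3S)-5-oxo-3-(prop-1-en-2-yl)-5-(pyridin-2-ylsulfanyl)pentylidene]butanedioate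
Conditions: 2,2'-dipyridyl disulfide, PPh3, CH2Cl2, rt
Reagents that add atoms: 2,2'-dipyridyl disulfide, c1ccc(SSc2ccccn2)nc1
Why: Mukaiyama redox condensation converts the free acid to the S-2-pyridyl thioester under neutral conditions that leave both esters and both alkenes alone.

**Fragment union and end game**

Step 11
Reactants: 8 (2S,3S,5S)-5-{[(tert-butyldimethylsilyl)oxy]methyl}-2-(iodomethyl)-5-methyloxolan-3-ol; 16 4-[(4-methoxyphenyl)methyl] 1-methyl (2Z)-2-[(3S)-5-oxo-3-(prop-1-en-2-yl)-5-(pyridin-2-ylsulfanyl)pentylidene]butanedioate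
Product: 17 methyl (2Z,5S)-8-[(2R,3S,5S)-5-{[(tert-butyldimethylsilyl)oxy]methyl}-3-hydroxy-5-methyloxolan-2-yl]-2-{2-[(4-methoxyphenyl)methoxy]-2-oxoethyl}-7-oxo-5-(prop-1-en-2-yl)oct-2-enoate
Conditions: NiCl2(dme) (10 mol %), dtbbpy (12 mol %), Mn powder, DMA, rt
Reagents that add atoms: none
Why: Nickel-catalysed reductive cross-electrophile ketone synthesis, in which zerovalent nickel inserts into the C(acyl)–S bond and the primary iodide delivers a C12 radical that is captured and reductively eliminated, forms C12–C13 without ever generating a β-alkoxy organometallic and without touching a stereocentre.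

Step 12
Reactants: 17 methyl (2Z,5S)-8-[(2R,3S,5S)-5-{[(tert-butyldimethylsilyl)oxy]methyl}-3-hydroxy-5-methyloxolan-2-yl]-2-{2-[(4-methoxyphenyl)methoxy]-2-oxoethyl}-7-oxo-5-(prop-1-en-2-yl)oct-2-enoate
Product: 18 methyl (2Z,5S)-8-[(2R,5S)-5-{[(tert-butyldimethylsilyl)oxy]methyl}-5-methyl-3-oxooxolan-2-yl]-2-{2-[(4-methoxyphenyl)methoxy]-2-oxoethyl}-7-oxo-5-(prop-1-en-2-yl)oct-2-enoate
Conditions: Dess–Martin periodinane, NaHCO3, CH2Cl2, 0 °C to rt
Reagents that add atoms: none
Why: Dess–Martin oxidation of the secondary alcohol under buffered, non-basic conditions should give the oxolan-3-one without epimerising the adjacent C11 or opening the β-alkoxy ketone.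

Step 13
Reactants: 18 methyl (2Z,5S)-8-[(2R,5S)-5-{[(tert-butyldimethylsilyl)oxy]methyl}-5-methyl-3-oxooxolan-2-yl]-2-{2-[(4-methoxyphenyl)methoxy]-2-oxoethyl}-7-oxo-5-(prop-1-en-2-yl)oct-2-enoate
Product: 19 methyl (2Z,5S)-8-[(2R,5S)-5-(hydroxymethyl)-5-methyl-3-oxooxolan-2-yl]-2-{2-[(4-methoxyphenyl)methoxy]-2-oxoethyl}-7-oxo-5-(prop-1-en-2-yl)oct-2-enoate
Conditions: HF·pyridine, pyridine, THF, 0 °C to rt
Reagents that add atoms: none
Why: Fluoride-mediated desilylation with buffered HF–pyridine is mildly acidic and spares the PMB ester, the enoate and the epimerisable C11.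

Step 14
Reactants: 19 methyl (2Z,5S)-8-[(2R,5S)-5-(hydroxymethyl)-5-methyl-3-oxooxolan-2-yl]-2-{2-[(4-methoxyphenyl)methoxy]-2-oxoethyl}-7-oxo-5-(prop-1-en-2-yl)oct-2-enoate
Product: 20 methyl (2Z,5S)-8-[(2R,5S)-5-(iodomethyl)-5-methyl-3-oxooxolan-2-yl]-2-{2-[(4-methoxyphenyl)methoxy]-2-oxoethyl}-7-oxo-5-(prop-1-en-2-yl)oct-2-enoate
Conditions: PPh3, I2, imidazole, toluene, 60 °C
Reagents that add atoms: iodine, II
Why: Appel-type iodination, in which the alkoxyphosphonium of the neopentyl C7 alcohol needs gentle heating for SN2 by iodide, installs the radical precursor next to the quaternary C8, which cannot be affected.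

Step 15
Reactants: 20 methyl (2Z,5S)-8-[(2R,5S)-5-(iodomethyl)-5-methyl-3-oxooxolan-2-yl]-2-{2-[(4-methoxyphenyl)methoxy]-2-oxoethyl}-7-oxo-5-(prop-1-en-2-yl)oct-2-enoate
Product: 21 (3Z,6S)-9-[(2R,5S)-5-(iodomethyl)-5-methyl-3-oxooxolan-2-yl]-3-(methoxycarbonyl)-8-oxo-6-(prop-1-en-2-yl)non-3-enoic acid
Conditions: CF3CO2H (5 vol %), anisole, CH2Cl2, 0 °C
Reagents that add atoms: none
Why: Acidolysis of the PMB ester through the stabilised benzyl cation, trapped by anisole, is fast at 0 °C and should spare the methyl ester, the alkyl iodide and the isopropenyl group.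

Step 16
Reactants: 21 (3Z,6S)-9-[(2R,5S)-5-(iodomethyl)-5-methyl-3-oxooxolan-2-yl]-3-(methoxycarbonyl)-8-oxo-6-(prop-1-en-2-yl)non-3-enoic acid
Product: 22 methyl (2Z,5S)-8-[(2R,5S)-5-(iodomethyl)-5-methyl-3-oxooxolan-2-yl]-7-oxo-2-[2-oxo-2-(pyridin-2-ylsulfanyl)ethyl]-5-(prop-1-en-2-yl)oct-2-enoate
Conditions: 2,2'-dipyridyl disulfide, PPh3, CH2Cl2, rt
Reagents that add atoms: 2,2'-dipyridyl disulfide, c1ccc(SSc2ccccn2)nc1
Why: Mukaiyama redox condensation activates the C6 acid as the S-2-pyridyl thioester under neutral conditions, PPh3 being unable to displace the neopentyl iodide.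

Step 17
Reactants: 22 methyl (2Z,5S)-8-[(2R,5S)-5-(iodomethyl)-5-methyl-3-oxooxolan-2-yl]-7-oxo-2-[2-oxo-2-(pyridin-2-ylsulfanyl)ethyl]-5-(prop-1-en-2-yl)oct-2-enoate
Product: 23 methyl (1R,5Z,8S,12R)-1-methyl-3,10,13-trioxo-8-(prop-1-en-2-yl)-15-oxabicyclo[10.2.1]pentadec-5-ene-5-carboxylate (CNP0163183.3)
Conditions: NiCl2(dme) (50 mol %), dtbbpy (55 mol %), Mn powder, DMA, 2 mM, syringe-pump addition of 22, rt
Reagents that add atoms: none
Why: Zerovalent nickel (from NiCl2(dme)/dtbbpy and Mn) inserts into the C6(acyl)–S bond of the thioester, the neopentyl C7–I bond is cleaved by halogen-atom abstraction at low-valent nickel, and the C7 radical is captured by the acyl–nickel species, whose reductive elimination from trivalent nickel forms C6–C7. The closest known reaction type is the nickel-catalysed reductive ketone synthesis from alkyl iodides and S-2-pyridyl thioesters (cross-electrophile coupling), here run intramolecularly under high dilution. The single ring closed is the 14-membered carbocycle (13-membered through the ether oxygen), formed by end-to-end radical capture and reductive elimination at nickel, not by a Baldwin-type attack, with the C3=C4 unit and the trans-2,5-disubstituted oxolanone pre-bending the chain. No stereocentre is created: C8 is quaternary and cannot invert next to the radical, and C1 and C11 are preserved because the medium is neutral and free of enolising base. The step needs chemoselectivity for the activated thioester over the methyl ester and the two ketones and for radical capture over β-alkoxy elimination of an organometallic, which the radical pathway and manganese as terminal reductant secure, while addition of the C7 radical to the isopropenyl or enoate alkenes would require medium or large rings and intermolecular coupling is suppressed by slow addition.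

**Compound list**

1 | (R)-(2-methyloxiran-2-yl)methanol [(R)-2-methylglycidol] | OC[C@]1(C)CO1 | starting material
2 | (S)-tert-butyldimethyl[(2-methyloxiran-2-yl)methoxy]silane | CC(C)(C)[Si](C)(C)OC[C@]1(C)CO1 | intermediate
3 | prop-2-yn-1-ol | C#CCO | starting material
4 | (5S)-6-[(tert-butyldimethylsilyl)oxy]-5-methylhex-2-yne-1,5-diol | CC(C)(C)[Si](C)(C)OC[C@](O)(C)CC#CCO | intermediate
5 | (2E,5S)-6-[(tert-butyldimethylsilyl)oxy]-5-methylhex-2-ene-1,5-diol | CC(C)(C)[Si](C)(C)OC[C@](O)(C)C/C=C/CO | intermediate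
6 | (2S)-3-[(tert-butyldimethylsilyl)oxy]-1-[(2S,3S)-3-(hydroxymethyl)oxiran-2-yl]-2-methylpropan-2-ol (epoxy alcohol) | CC(C)(C)[Si](C)(C)OC[C@](O)(C)C[C@@H]1O[C@H]1CO | intermediate
7 | (2R,3S,5S)-5-{[(tert-butyldimethylsilyl)oxy]methyl}-2-(hydroxymethyl)-5-methyloxolan-3-ol | CC(C)(C)[Si](C)(C)OC[C@]1(C)C[C@H](O)[C@@H](CO)O1 | intermediate
8 | (2S,3S,5S)-5-{[(tert-butyldimethylsilyl)oxy]methyl}-2-(iodomethyl)-5-methyloxolan-3-ol | CC(C)(C)[Si](C)(C)OC[C@]1(C)C[C@H](O)[C@@H](CI)O1 | intermediate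
9 | (S)-(+)-carvone [(5S)-2-methyl-5-(prop-1-en-2-yl)cyclohex-2-en-1-one] | CC1=CC[C@@H](CC1=O)C(C)=C | starting material
10 | (1S,4S,6S)-1-methyl-4-(prop-1-en-2-yl)-7-oxabicyclo[4.1.0]heptan-2-one | C[C@]12O[C@H]1C[C@H](C(C)=C)CC2=O | intermediate
11 | (3S)-5-oxo-3-(prop-1-en-2-yl)pentanoic acid | OC(=O)C[C@@H](C(C)=C)CC=O | intermediate
12 | methyl 2-[bis(2,2,2-trifluoroethoxy)phosphoryl]acetate | COC(=O)CP(=O)(OCC(F)(F)F)OCC(F)(F)F | starting material
13 | (4-methoxyphenyl)methyl 2-bromoacetate | COc1ccc(COC(=O)CBr)cc1 | starting material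
14 | 4-[(4-methoxyphenyl)methyl] 1-methyl 2-[bis(2,2,2-trifluoroethoxy)phosphoryl]butanedioate (racemic) | COC(=O)C(CC(=O)OCc1ccc(OC)cc1)P(=O)(OCC(F)(F)F)OCC(F)(F)F | intermediate
15 | (3S,5Z)-6-(methoxycarbonyl)-8-[(4-methoxyphenyl)methoxy]-8-oxo-3-(prop-1-en-2-yl)oct-5-enoic acid | OC(=O)C[C@@H](C(C)=C)C/C=C(\C(=O)OC)CC(=O)OCc1ccc(OC)cc1 | intermediate
16 | 4-[(4-methoxyphenyl)methyl] 1-methyl (2Z)-2-[(3S)-5-oxo-3-(prop-1-en-2-yl)-5-(pyridin-2-ylsulfanyl)pentylidene]butanedioate | O=C(C[C@@H](C(C)=C)C/C=C(\C(=O)OC)CC(=O)OCc1ccc(OC)cc1)Sc1ccccn1 | intermediate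
17 | methyl (2Z,5S)-8-[(2R,3S,5S)-5-{[(tert-butyldimethylsilyl)oxy]methyl}-3-hydroxy-5-methyloxolan-2-yl]-2-{2-[(4-methoxyphenyl)methoxy]-2-oxoethyl}-7-oxo-5-(prop-1-en-2-yl)oct-2-enoate | CC(C)(C)[Si](C)(C)OC[C@]1(C)C[C@H](O)[C@@H](CC(=O)C[C@@H](C(C)=C)C/C=C(\C(=O)OC)CC(=O)OCc2ccc(OC)cc2)O1 | intermediate
18 | methyl (2Z,5S)-8-[(2R,5S)-5-{[(tert-butyldimethylsilyl)oxy]methyl}-5-methyl-3-oxooxolan-2-yl]-2-{2-[(4-methoxyphenyl)methoxy]-2-oxoethyl}-7-oxo-5-(prop-1-en-2-yl)oct-2-enoate | CC(C)(C)[Si](C)(C)OC[C@]1(C)CC(=O)[C@@H](CC(=O)C[C@@H](C(C)=C)C/C=C(\C(=O)OC)CC(=O)OCc2ccc(OC)cc2)O1 | intermediate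
19 | methyl (2Z,5S)-8-[(2R,5S)-5-(hydroxymethyl)-5-methyl-3-oxooxolan-2-yl]-2-{2-[(4-methoxyphenyl)methoxy]-2-oxoethyl}-7-oxo-5-(prop-1-en-2-yl)oct-2-enoate | OC[C@]1(C)CC(=O)[C@@H](CC(=O)C[C@@H](C(C)=C)C/C=C(\C(=O)OC)CC(=O)OCc2ccc(OC)cc2)O1 | intermediate
20 | methyl (2Z,5S)-8-[(2R,5S)-5-(iodomethyl)-5-methyl-3-oxooxolan-2-yl]-2-{2-[(4-methoxyphenyl)methoxy]-2-oxoethyl}-7-oxo-5-(prop-1-en-2-yl)oct-2-enoate | IC[C@]1(C)CC(=O)[C@@H](CC(=O)C[C@@H](C(C)=C)C/C=C(\C(=O)OC)CC(=O)OCc2ccc(OC)cc2)O1 | intermediate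
21 | (3Z,6S)-9-[(2R,5S)-5-(iodomethyl)-5-methyl-3-oxooxolan-2-yl]-3-(methoxycarbonyl)-8-oxo-6-(prop-1-en-2-yl)non-3-enoic acid | IC[C@]1(C)CC(=O)[C@@H](CC(=O)C[C@@H](C(C)=C)C/C=C(\C(=O)OC)CC(=O)O)O1 | intermediate
22 | methyl (2Z,5S)-8-[(2R,5S)-5-(iodomethyl)-5-methyl-3-oxooxolan-2-yl]-7-oxo-2-[2-oxo-2-(pyridin-2-ylsulfanyl)ethyl]-5-(prop-1-en-2-yl)oct-2-enoate | IC[C@]1(C)CC(=O)[C@@H](CC(=O)C[C@@H](C(C)=C)C/C=C(\C(=O)OC)CC(=O)Sc2ccccn2)O1 | intermediate
23 | methyl (1R,5Z,8S,12R)-1-methyl-3,10,13-trioxo-8-(prop-1-en-2-yl)-15-oxabicyclo[10.2.1]pentadec-5-ene-5-carboxylate (CNP0163183.3) | C=C(C)[C@H]1C/C=C(\C(=O)OC)CC(=O)C[C@]2(C)CC(=O)[C@@H](CC(=O)C1)O2 | target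

**Step count and risks**

Total step count: 17. Longest linear sequence: 12 steps (steps 1–5 and 11–17).

Steps most likely to fail:

Step 17 (macrocyclisation). The closure may be overtaken by intermolecular coupling to oligomers, by reduction of the C7 radical before capture, or by decarbonylation of the β,γ-unsaturated acyl–nickel intermediate. The fallback closes the same C6–C7 bond as an alkene by ring-closing metathesis and then oxidises it; it sets out from 11 (with 12 and 8) and comes back to the route at 23. Phosphonate 12 would be alkylated with allyl bromide (NaH, THF) to methyl 2-[bis(2,2,2-trifluoroethoxy)phosphoryl]pent-4-enoate F1. Still–Gennari olefination of 11 with F1 should give (3S,5Z)-6-(methoxycarbonyl)-3-(prop-1-en-2-yl)nona-5,8-dienoic acid F2, which is converted as in step 10 to its S-2-pyridyl thioester F3. Nickel coupling with 8 as in step 11 should give the hydroxy ketone F4, Dess–Martin oxidation the oxolanone F5, and HF·pyridine the primary alcohol F6. A second Dess–Martin oxidation gives the C7 aldehyde F7, and aldehyde-selective methylenation (CH2I2, Zn, Ti(OiPr)4, THF) the C8-vinyl diene F8. Second-generation Grubbs catalyst at high dilution (CH2Cl2, 40 °C) should close the 14-membered ring as the C6=C7 alkene F9; the isopropenyl group cannot compete because the seven-membered ring it would form would contain the trans C3=C4 bond. A Wacker oxidation of this internal alkene (Pd(OAc)2, 1,4-benzoquinone, aqueous HBF4, DMA/MeCN) should then place the carbonyl at C6, distal to the allylic ether oxygen and to the quaternary C8, to give 23.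

Step 14 (neopentyl iodination). Substitution at the neopentyl, β-oxygenated C7 may be slow enough at 60 °C that epimerisation at C11 or retro-oxa-Michael opening of the 1,4-diketone competes. The fallback separates activation from substitution; it sets out from 19 and comes back at 20. Alcohol 19 would be converted with Tf2O and 2,6-di-tert-butyl-4-methylpyridine (CH2Cl2, −78 °C) to the C7 trifluoromethanesulfonate F10, which is displaced by n-Bu4NI in toluene at room temperature to give 20.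

Step 4 (epoxidation and 5-endo cyclisation). The tertiary hydroxyl may fail to open the epoxide at C11, the carbon next to the CH2OH group, so that 4-exo or intermolecular opening at C10 competes. The fallback avoids the epoxide; it sets out from 4 and comes back at 7. A cationic gold catalyst made from AuCl(PPh3) and AgOTf (THF, rt) should cycloisomerise 4 by 5-endo-dig attack of the C8 hydroxyl to the enol ether [(2S)-2-{[(tert-butyldimethylsilyl)oxy]methyl}-2-methyl-2,3-dihydrofuran-5-yl]methanol F11. Asymmetric hydroboration with monoisopinocampheylborane (the enantiomer that delivers hydrogen to C11 on the face cis to the CH2OTBS group), followed by NaOH/H2O2, places boron and then hydroxyl at C10 syn to the new C11–H and should give 7.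

Further compounds
F1 | step 17 | methyl 2-[bis(2,2,2-trifluoroethoxy)phosphoryl]pent-4-enoate (racemic) | C=CCC(C(=O)OC)P(=O)(OCC(F)(F)F)OCC(F)(F)F
F2 | step 17 | (3S,5Z)-6-(methoxycarbonyl)-3-(prop-1-en-2-yl)nona-5,8-dienoic acid | OC(=O)C[C@@H](C(C)=C)C/C=C(\C(=O)OC)CC=C
F3 | step 17 | methyl (2Z,5S)-7-oxo-2-(prop-2-en-1-yl)-5-(prop-1-en-2-yl)-7-(pyridin-2-ylsulfanyl)hept-2-enoate | O=C(C[C@@H](C(C)=C)C/C=C(\C(=O)OC)CC=C)Sc1ccccn1
F4 | step 17 | methyl (2Z,5S)-8-[(2R,3S,5S)-5-{[(tert-butyldimethylsilyl)oxy]methyl}-3-hydroxy-5-methyloxolan-2-yl]-7-oxo-2-(prop-2-en-1-yl)-5-(prop-1-en-2-yl)oct-2-enoate | CC(C)(C)[Si](C)(C)OC[C@]1(C)C[C@H](O)[C@@H](CC(=O)C[C@@H](C(C)=C)C/C=C(\C(=O)OC)CC=C)O1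
F5 | step 17 | methyl (2Z,5S)-8-[(2R,5S)-5-{[(tert-butyldimethylsilyl)oxy]methyl}-5-methyl-3-oxooxolan-2-yl]-7-oxo-2-(prop-2-en-1-yl)-5-(prop-1-en-2-yl)oct-2-enoate | CC(C)(C)[Si](C)(C)OC[C@]1(C)CC(=O)[C@@H](CC(=O)C[C@@H](C(C)=C)C/C=C(\C(=O)OC)CC=C)O1
F6 | step 17 | methyl (2Z,5S)-8-[(2R,5S)-5-(hydroxymethyl)-5-methyl-3-oxooxolan-2-yl]-7-oxo-2-(prop-2-en-1-yl)-5-(prop-1-en-2-yl)oct-2-enoate | OC[C@]1(C)CC(=O)[C@@H](CC(=O)C[C@@H](C(C)=C)C/C=C(\C(=O)OC)CC=C)O1
F7 | step 17 | methyl (2Z,5S)-8-[(2R,5S)-5-formyl-5-methyl-3-oxooxolan-2-yl]-7-oxo-2-(prop-2-en-1-yl)-5-(prop-1-en-2-yl)oct-2-enoate | O=C[C@]1(C)CC(=O)[C@@H](CC(=O)C[C@@H](C(C)=C)C/C=C(\C(=O)OC)CC=C)O1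
F8 | step 17 | methyl (2Z,5S)-8-[(2R,5S)-5-ethenyl-5-methyl-3-oxooxolan-2-yl]-7-oxo-2-(prop-2-en-1-yl)-5-(prop-1-en-2-yl)oct-2-enoate | C=C[C@]1(C)CC(=O)[C@@H](CC(=O)C[C@@H](C(C)=C)C/C=C(\C(=O)OC)CC=C)O1
F9 | step 17 | methyl (1S,5Z,8S,12R)-1-methyl-10,13-dioxo-8-(prop-1-en-2-yl)-15-oxabicyclo[10.2.1]pentadeca-2,5-diene-5-carboxylate (C2=C3 geometry open) | C=C(C)[C@H]1C/C=C(\C(=O)OC)CC=C[C@]2(C)CC(=O)[C@@H](CC(=O)C1)O2
F10 | step 14 | methyl (2Z,5S)-2-{2-[(4-methoxyphenyl)methoxy]-2-oxoethyl}-8-[(2R,5S)-5-methyl-3-oxo-5-{[(trifluoromethanesulfonyl)oxy]methyl}oxolan-2-yl]-7-oxo-5-(prop-1-en-2-yl)oct-2-enoate | FC(F)(F)S(=O)(=O)OC[C@]1(C)CC(=O)[C@@H](CC(=O)C[C@@H](C(C)=C)C/C=C(\C(=O)OC)CC(=O)OCc2ccc(OC)cc2)O1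
F11 | step 4 | [(2S)-2-{[(tert-butyldimethylsilyl)oxy]methyl}-2-methyl-2,3-dihydrofuran-5-yl]methanol | CC(C)(C)[Si](C)(C)OC[C@]1(C)CC=C(CO)O1
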